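The data were computed with constants of no real substance; the scatter is artificial.

Slowness is what makes these runs easy to read. The north-east run climbs from 12.4 % at 8.00 h to 30.3 % at 20.0 h, a factor of 2.44 in product for 2.50 in time. That line is nearly straight, so you can let a reading at one time stand for the rate near the conversion asked about.

all flasks: starting material 0.066 M
- south-west: enzyme 0.02 mol%; added ligand 5.2 µM; run made earlier
- north-west: enzyme 0.02 mol%; added ligand 12 µM; run made earlier
- north-east: enzyme 0.04 mol%; added ligand 7.7 µM; run made earlier
- flask: enzyme 0.02 mol%; added ligand 7.7 µM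

| run | time / h | product / % |
|---|---|---|
| south-west | 4.00 | 4.5 |
| south-west | 8.00 | 7.9 |
| south-west | 10.0 | 11.5 |
| south-west | 15.0 | 15.5 |
| south-west | 20.0 | 20.8 |
| north-west | 1.50 | 0.8 |
| north-west | 5.00 | 5.2 |
| north-west | 8.00 | 8.4 |
| north-west | 12.0 | 11.7 |
| north-west | 20.0 | 19.2 |
| north-east | 4.00 | 5.7 |
| north-east | 8.00 | 12.4 |
| north-east | 10.0 | 14.8 |
| north-east | 15.0 | 21.8 |
| north-east | 20.0 | 30.3 |

(readings scatter by 0.5 percentage points)



* factor on the rate of making product when 10 % of the starting material are converted if enzyme is charged twice over
* factor on the rate when 10 % of the starting material are converted if enzyme is charged at 0.2 mol% instead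

At 20.0 h the south-west and north-west runs, whose c(added ligand) brackets that of the flask, read 20.8 % and 19.2 %, so I take their mean for enzyme at 0.02 mol%. The north-east run, with twice that enzyme, reads 1.51 times this mean. From this reading, with its scatter of 0.5 percentage points, comes the quantity to carry: the power to which the rate follows the enzyme charge, n = 0.599, the apparent order in enzyme. I commit to 1.51 for the doubling and, holding n over ten times the charge, to 3.97 for 0.2 mol%.

The forecast, calling the order "close to half order", gives 1.47 and 3.1, the second lower than my figure. The flask gives 1.50 and 3.62.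

    starting material + enzyme ⇌ starting complex (K = 41.8 M⁻¹, k = 485 M⁻¹ s⁻¹)
    starting complex ⇌ enzyme + product (K = 0.747 M, k = 0.106 s⁻¹)
    enzyme + added ligand ⇌ idle complex (K = 3.60 × 10⁵ M⁻¹, k = 392 M⁻¹ s⁻¹)
    2 starting complex ⇌ resting dimer, settled at all times (K = 1.44 × 10⁶ M⁻¹)

Carried back, 1.50 means an order of 0.585 for this flask, and 3.62 at 0.2 mol% means 0.559, lower than n, so my power overshot there by a factor of 1.10. In the flask at 7.45 h, enzyme has a half-life of 0.080 h by its forward step with added ligand alone, far shorter than the time the flask has then run, and idle complex goes from 11.3 % of the catalyst at 1.50 h to 11.8 % at 7.50 h. At that last time the flask's resting dimer, the resting state, in which each dimer counts as two, holds 69.3 % of the catalyst.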